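The route rests on reading the cis C3/C4 dimethyl pair of the oxolane ring, both methyls anti to the aryl groups on C2 and C5, as the two CH2 arms of a cis-fused thiolane. One (3+2) cycloaddition of the parent thiocarbonyl ylide to the C3=C4 bond of an enantiopure 5-aryl butenolide makes both C–CH2 bonds, closes the thiolane anti to the C5 aryl group and sets C3 and C4; the bicycle then directs the second aryl group to the convex face at C2, and nickel later turns the thiolane into the methyls. The precursor is (S)-5-[4-(benzyloxy)phenyl]furan-2(5H)-one, its phenol carried as a benzyl ether because the ylide is released with fluoride.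

Key step: step 5

Remark: all three phenols are carried as benzyl ethers (inert to fluoride, Grignard and zinc reagents, removed in the final nickel step); benzenesulfinic acid 20 is taken as the free acid, liberated from its commercial sodium salt shortly before use.

**Butenolide arm**

Step 1
Reactants: 1 4-(benzyloxy)benzaldehyde; 2 vinylmagnesium bromide
Product: 3 rac-1-[4-(benzyloxy)phenyl]prop-2-en-1-ol
Conditions: 2 (1.2 equiv), THF, −78 → 0 °C; aq NH4Cl
Reagents that add atoms: vinylmagnesium bromide (2), C=C[Mg]Br
Why: Grignard 1,2-addition of a vinyl nucleophile to an aromatic aldehyde should give the allylic alcohol cleanly; the carbinol centre forms racemic and is resolved in step 2.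

Step 2
Reactants: 3 rac-1-[4-(benzyloxy)phenyl]prop-2-en-1-ol
Product: 4 (S)-1-[4-(benzyloxy)phenyl]prop-2-en-1-ol
Conditions: Novozym 435 (immobilised CAL-B), vinyl acetate (3 equiv), MTBE, 30 °C, run to slightly past half conversion; chromatography
Reagents that add atoms: none
Why: Lipase-catalysed kinetic resolution by transesterification follows the Kazlauskas rule (aryl as large, vinyl as medium group), so the (R)-alcohol should be acetylated and the (S)-alcohol left behind, its ee rising as conversion passes one half.

Step 3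
Reactants: 4 (S)-1-[4-(benzyloxy)phenyl]prop-2-en-1-ol; 5 acryloyl chloride
Product: 6 (S)-1-[4-(benzyloxy)phenyl]prop-2-en-1-yl prop-2-enoate
Conditions: 5 (1.3 equiv), Et3N (1.5 equiv), CH2Cl2, −20 → 0 °C; NaHCO3 work-up
Reagents that add atoms: acryloyl chloride (5), C=CC(Cl)=O
Why: O-acylation of the secondary alcohol with an acid chloride and an amine base does not touch the C–O stereocentre, and the cold, buffered conditions should prevent ionisation of the p-alkoxybenzylic allylic ester.

Step 4
Reactants: 6 (S)-1-[4-(benzyloxy)phenyl]prop-2-en-1-yl prop-2-enoate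
Product: 7 (S)-5-[4-(benzyloxy)phenyl]furan-2(5H)-one
Conditions: Grubbs II (5 mol %), CH2Cl2 (0.01 M), 40 °C
Reagents that add atoms: none
Why: Ring-closing metathesis of an allyl acrylate with a second-generation ruthenium carbene is the standard entry to 5-substituted furan-2(5H)-ones, is driven by loss of ethene and leaves C5 untouched under neutral conditions.

Step 5
Reactants: 7 (S)-5-[4-(benzyloxy)phenyl]furan-2(5H)-one; 8 chloromethyl trimethylsilylmethyl sulfide
Product: 10 (3S,3aS,6aR)-3-[4-(benzyloxy)phenyl]tetrahydro-1H-thieno[3,4-c]furan-1-one (cis-fused thiolane–lactone; aryl on the convex face), via thiocarbonyl ylide 9 (not isolated)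
Conditions: CsF (anhydrous, 3 equiv), 8 (2.5 equiv, slow addition), MeCN, 20 °C
Reagents that add atoms: chloromethyl trimethylsilylmethyl sulfide (8), C[Si](C)(C)CSCCl
Why: Fluoride attacks the silicon of 8 and chloride leaves from the other carbon, releasing the parent thiocarbonyl ylide 9, an electron-rich allyl-anion-type 1,3-dipole that adds in a concerted, suprafacial [π4s+π2s] step to the electron-poor C3=C4 bond of 7. The closest known reaction type is the fluoride-induced thiocarbonyl ylide (3+2) cycloaddition of this same reagent with butenolides, maleates and enones. The thiolane is closed by this intermolecular cycloaddition, both C–CH2 bonds forming in one step on a ring alkene, so the ring fusion can only be cis. The two new stereocentres (lactone C3 and C4, ring atoms C6a and C3a of 10) are controlled by the C5 aryl group, which shields one π-face and sends the dipole to the other, so the aryl group ends on the convex side of the bicycle. The step needs π-facial selectivity, secured by that adjacent aryl-bearing sp3 centre, and configurational integrity at C5, secured by the weakly basic heterogeneous CsF/MeCN system, the slow addition of 8 and a benzyl ether that fluoride cannot cleave to a phenoxide.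

**Aryl bromide arm**

Step 6
Reactants: 11 5'-bromo-2'-hydroxyacetophenone; 12 benzyl bromide
Product: 13 1-[2-(benzyloxy)-5-bromophenyl]ethan-1-one
Conditions: 12 (1.1 equiv), K2CO3 (1.5 equiv), DMF, 50 °C
Reagents that add atoms: benzyl bromide (12), BrCc1ccccc1
Why: Williamson etherification of the phenol should be clean, and a benzyl ether, unlike an ortho silyl ether, cannot migrate to the tertiary alkoxide formed in step 7.

Step 7
Reactants: 13 1-[2-(benzyloxy)-5-bromophenyl]ethan-1-one; 14 4-(benzyloxy)benzyl chloride
Product: 16 rac-2-[2-(benzyloxy)-5-bromophenyl]-1-[4-(benzyloxy)phenyl]propan-2-ol, via [4-(benzyloxy)benzyl]magnesium chloride 15 (not isolated)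
Conditions: 14 (1.6 equiv), Mg, THF, 0 °C (slow addition); then 13, THF, 0 °C → rt; aq NH4Cl
Reagents that add atoms: 4-(benzyloxy)benzyl chloride (14), ClCc1ccc(OCc2ccccc2)cc1
Why: Grignard addition of a benzylic magnesium chloride to the aryl methyl ketone should give the tertiary alcohol, the aryl bromide being inert to this reagent at 0 °C; the new tertiary centre is racemic and is removed in step 8.

Step 8
Reactants: 16 rac-2-[2-(benzyloxy)-5-bromophenyl]-1-[4-(benzyloxy)phenyl]propan-2-ol
Product: 17 (E)-1-(benzyloxy)-2-{1-[4-(benzyloxy)phenyl]prop-1-en-2-yl}-4-bromobenzene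
Conditions: p-TsOH·H2O (5 mol %), toluene, reflux, Dean–Stark; crystallisation or chromatography to geometric purity
Reagents that add atoms: none
Why: Acid-catalysed E1 dehydration of the tertiary benzylic alcohol under equilibrating conditions should favour the conjugated trisubstituted (E)-stilbene with the aryl groups trans, which must be freed from Z and terminal isomers before step 9 because these would lower the ee.

Step 9
Reactants: 17 (E)-1-(benzyloxy)-2-{1-[4-(benzyloxy)phenyl]prop-1-en-2-yl}-4-bromobenzene
Product: 18 (R)-1-(benzyloxy)-2-{1-[4-(benzyloxy)phenyl]propan-2-yl}-4-bromobenzene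
Conditions: [Ir(cod)((S)-tBu-PHOX)]BArF (1–2 mol %), H2 (50 bar), CH2Cl2, rt
Reagents that add atoms: none
Why: Iridium–PHOX asymmetric hydrogenation of unfunctionalised trisubstituted (E)-aryl alkenes (the (E)-α-methylstilbene class) should add H2 to one enantioface and set the benzylic centre as R, the ligand enantiomer being chosen by analogy with (E)-1,2-diphenylpropene and checked on small scale, while the aryl bromide and benzyl ethers are inert to the homogeneous catalyst.

**Union and end-game**

Step 10
Reactants: 10 (3S,3aS,6aR)-3-[4-(benzyloxy)phenyl]tetrahydro-1H-thieno[3,4-c]furan-1-one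
Product: 19 3-[4-(benzyloxy)phenyl]tetrahydro-1H,3H-thieno[3,4-c]furan-1-ol (lactol; anomeric mixture; ring configuration as in 10)
Conditions: DIBAL-H (1.1 equiv), CH2Cl2, −78 °C; Rochelle salt
Reagents that add atoms: none
Why: Partial reduction of a γ-lactone with one equivalent of DIBAL-H at −78 °C stops at the aluminium hemiacetal, which gives the lactol on work-up without touching a ring stereocentre; the anomeric configuration is of no consequence.

Step 11
Reactants: 19 lactol; 20 benzenesulfinic acid
Product: 21 3-[4-(benzyloxy)phenyl]-1-(phenylsulfonyl)tetrahydro-1H,3H-thieno[3,4-c]furan (anomeric sulfone; mixture at C1; ring configuration as in 10)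
Conditions: 20 (3 equiv), CaCl2 (powdered), CH2Cl2, rt
Reagents that add atoms: benzenesulfinic acid (20), OS(=O)c1ccccc1
Why: Acid-promoted exchange of the anomeric hydroxyl for the sulfur of a sulfinate via the oxocarbenium ion is the established preparation of 2-sulfonyl cyclic ethers, and the configuration at the sulfonyl carbon is erased again in step 12.

Step 12
Reactants: 21 anomeric sulfone; 18 (R)-1-(benzyloxy)-2-{1-[4-(benzyloxy)phenyl]propan-2-yl}-4-bromobenzene
Product: 24 (1R,3S,3aS,6aR)-1-{4-(benzyloxy)-3-[(2R)-1-(4-(benzyloxy)phenyl)propan-2-yl]phenyl}-3-[4-(benzyloxy)phenyl]tetrahydro-1H,3H-thieno[3,4-c]furan (both aryl groups on the convex face), via arylmagnesium bromide 22 (not isolated), via diarylzinc 23 (not isolated)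
Conditions: 18 (2.4 equiv), Mg, THF, 50 °C; ZnBr2 (1.2 equiv), THF, rt; then 21 (1 equiv), THF, rt
Reagents that add atoms: aryl bromide 18 (delivered as diarylzinc 23), C[C@H](Cc1ccc(OCc2ccccc2)cc1)c1cc(Br)ccc1OCc1ccccc1
Why: Substitution of 2-sulfonyl cyclic ethers by diorganozinc reagents made from Grignard reagents and zinc bromide is known chemistry in which the magnesium and zinc halides ionise the sulfone to the oxocarbenium ion, and the aryl group should enter C2 from the convex face of the cis-fused bicycle, anti to the C3 methylene, which sets C2 with the new aryl cis to the C5 aryl and trans to the thiolane.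

Step 13
Reactants: 24 tri-O-benzyl thiolane-fused diaryloxolane
Product: 25 (2R,3R,4S,5S)-2-{4-hydroxy-3-[(2R)-1-(4-hydroxyphenyl)propan-2-yl]phenyl}-5-(4-hydroxyphenyl)-3,4-dimethyloxolane (CNP0232576.1)
Conditions: Raney Ni (W-2, washed neutral, large excess), H2 (1 atm), EtOH–THF, rt → 40 °C
Reagents that add atoms: none
Why: Raney nickel hydrogenolysis cleaves both C–S bonds, turning the two sulfur-bound methylenes into methyl groups without involving a stereocentre, and the same nickel/hydrogen system is a classical reagent for hydrogenolysis of aryl benzyl ethers, whereas the benzylic C–O bonds of the oxolane should survive neutral conditions near room temperature.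

**Compound list**

1 | 4-(benzyloxy)benzaldehyde | O=Cc1ccc(OCc2ccccc2)cc1 | starting material
2 | vinylmagnesium bromide | C=C[Mg]Br | starting material
3 | rac-1-[4-(benzyloxy)phenyl]prop-2-en-1-ol | C=CC(O)c1ccc(OCc2ccccc2)cc1 | intermediate
4 | (S)-1-[4-(benzyloxy)phenyl]prop-2-en-1-ol | C=C[C@H](O)c1ccc(OCc2ccccc2)cc1 | intermediate
5 | acryloyl chloride | C=CC(Cl)=O | starting material
6 | (S)-1-[4-(benzyloxy)phenyl]prop-2-en-1-yl prop-2-enoate | C=CC(=O)O[C@@H](C=C)c1ccc(OCc2ccccc2)cc1 | intermediate
7 | (S)-5-[4-(benzyloxy)phenyl]furan-2(5H)-one | O=C1C=C[C@@H](c2ccc(OCc3ccccc3)cc2)O1 | intermediate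
8 | chloromethyl trimethylsilylmethyl sulfide | C[Si](C)(C)CSCCl | starting material
9 | thioformaldehyde S-methylide (parent thiocarbonyl ylide) | C=[S+][CH2-] | intermediate
10 | (3S,3aS,6aR)-3-[4-(benzyloxy)phenyl]tetrahydro-1H-thieno[3,4-c]furan-1-one | C2[C@@H]1[C@H](CS2)[C@@H](c3ccc(OCc4ccccc4)cc3)OC1=O | intermediate
11 | 5'-bromo-2'-hydroxyacetophenone | CC(=O)c1cc(Br)ccc1O | starting material
12 | benzyl bromide | BrCc1ccccc1 | starting material
13 | 1-[2-(benzyloxy)-5-bromophenyl]ethan-1-one | CC(=O)c1cc(Br)ccc1OCc1ccccc1 | intermediate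
14 | 4-(benzyloxy)benzyl chloride | ClCc1ccc(OCc2ccccc2)cc1 | starting material
15 | [4-(benzyloxy)benzyl]magnesium chloride | Cl[Mg]Cc1ccc(OCc2ccccc2)cc1 | intermediate
16 | rac-2-[2-(benzyloxy)-5-bromophenyl]-1-[4-(benzyloxy)phenyl]propan-2-ol | CC(O)(Cc1ccc(OCc2ccccc2)cc1)c1cc(Br)ccc1OCc1ccccc1 | intermediate
17 | (E)-1-(benzyloxy)-2-{1-[4-(benzyloxy)phenyl]prop-1-en-2-yl}-4-bromobenzene | C/C(=C\c1ccc(OCc2ccccc2)cc1)c1cc(Br)ccc1OCc1ccccc1 | intermediate
18 | (R)-1-(benzyloxy)-2-{1-[4-(benzyloxy)phenyl]propan-2-yl}-4-bromobenzene | C[C@H](Cc1ccc(OCc2ccccc2)cc1)c1cc(Br)ccc1OCc1ccccc1 | intermediate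
19 | 3-[4-(benzyloxy)phenyl]tetrahydro-1H,3H-thieno[3,4-c]furan-1-ol (lactol, anomeric mixture, ring configuration as in 10) | C2[C@@H]1[C@H](CS2)[C@@H](c3ccc(OCc4ccccc4)cc3)OC1O | intermediate
20 | benzenesulfinic acid | OS(=O)c1ccccc1 | starting material
21 | 3-[4-(benzyloxy)phenyl]-1-(phenylsulfonyl)tetrahydro-1H,3H-thieno[3,4-c]furan (anomeric mixture, ring configuration as in 10) | C2[C@@H]1[C@H](CS2)[C@@H](c3ccc(OCc4ccccc4)cc3)OC1S(=O)(=O)c1ccccc1 | intermediate
22 | {4-(benzyloxy)-3-[(2R)-1-(4-(benzyloxy)phenyl)propan-2-yl]phenyl}magnesium bromide | C[C@H](Cc1ccc(OCc2ccccc2)cc1)c1cc([Mg]Br)ccc1OCc1ccccc1 | intermediate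
23 | bis{4-(benzyloxy)-3-[(2R)-1-(4-(benzyloxy)phenyl)propan-2-yl]phenyl}zinc | C[C@H](Cc1ccc(OCc2ccccc2)cc1)c1cc([Zn]c2ccc(OCc3ccccc3)c([C@H](C)Cc3ccc(OCc4ccccc4)cc3)c2)ccc1OCc1ccccc1 | intermediate
24 | (1R,3S,3aS,6aR)-1-{4-(benzyloxy)-3-[(2R)-1-(4-(benzyloxy)phenyl)propan-2-yl]phenyl}-3-[4-(benzyloxy)phenyl]tetrahydro-1H,3H-thieno[3,4-c]furan | C2[C@@H]1[C@H](CS2)[C@@H](c3ccc(OCc4ccccc4)cc3)O[C@H]1c1ccc(OCc3ccccc3)c([C@H](C)Cc3ccc(OCc4ccccc4)cc3)c1 | intermediate
25 | (2R,3R,4S,5S)-2-{4-hydroxy-3-[(2R)-1-(4-hydroxyphenyl)propan-2-yl]phenyl}-5-(4-hydroxyphenyl)-3,4-dimethyloxolane (CNP0232576.1) | C[C@@H]1[C@H](C)[C@@H](c2ccc(O)cc2)O[C@H]1c1ccc(O)c([C@H](C)Cc2ccc(O)cc2)c1 | target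

**Step count and risks**

Total: 13 steps. Longest linear sequence: 9 steps (steps 1–5 and 10–13); the aryl bromide arm (steps 6–9) joins at step 12.

The three steps most likely to fail:

1. Step 5. Fluoride may deprotonate C5 of the butenolide to the aromatic 2-oxyfuran anion and erode the ee, or the ylide may self-condense faster than it adds. The fallback sets out from 7 and builds the two methyl groups one at a time by known enolate chemistry instead of by cycloaddition. Conjugate addition of Me2CuLi (TMSCl, THF, −78 °C) anti to the aryl group would give the trans 4-methyl lactone F1. Enolate methylation (LiHMDS, MeI, −78 °C) anti to the C4 methyl would give the 3,4-trans dimethyl lactone F2. Re-enolisation (LDA, −78 °C) and kinetic protonation with a bulky phenol from the face opposite the C4 methyl would give the 3,4-cis dimethyl lactone F3. DIBAL-H would then give the lactol F4, benzenesulfinic acid the sulfone F5, and diarylzinc 23 the tri-O-benzyl ether F6, the aryl entering anti to the C3 methyl. Hydrogenolysis (H2, Pd/C, EtOAc–MeOH) would bring the sequence back to the route at 25.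

2. Step 12. Aryl transfer from the hindered diarylzinc may be too slow, so that the oxocarbenium ion loses a proton to the enol ether or returns to the sulfone, and the facial preference could be lower than expected. The fallback sets out from 19 and 18 and replaces the organometallic by a Friedel–Crafts C-arylation. Acetylation of 19 (Ac2O, pyridine, DMAP, CH2Cl2, 0 °C) would give the lactol acetate F7. Bromine–lithium exchange on 18 (n-BuLi, THF, −78 °C) and protonation would give the arene F8. BF3·OEt2 in CH2Cl2 (−78 → −40 °C) should then join F7 and an excess of F8 at the position para to the benzyloxy group of the 2-alkylated ring, again from the convex face, coming back to the route at 24.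

3. Step 13. Hydrogenolysis may not stop at the C–S and ArO–CH2Ph bonds but also open a benzylic C–O bond of the oxolane, or debenzylation may stall on sulfided nickel. The fallback sets out from 24 and separates the two reductions. Nickel boride (NiCl2·6H2O, NaBH4, MeOH–THF, 0 °C) would remove sulfur only and give the tri-O-benzyl ether F9 (the same structure as F6). Hydrogenolysis over Pd/C (H2, 1 atm, EtOAc–MeOH, rt), now free of sulfur, would come back to the route at 25.

Further compounds
F1 | step 5 | (4S,5S)-5-[4-(benzyloxy)phenyl]-4-methyldihydrofuran-2(3H)-one | O=C1C[C@H](C)[C@@H](c2ccc(OCc3ccccc3)cc2)O1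
F2 | step 5 | (3S,4S,5S)-5-[4-(benzyloxy)phenyl]-3,4-dimethyldihydrofuran-2(3H)-one (3,4-trans) | C[C@H]1[C@H](C)[C@@H](c2ccc(OCc3ccccc3)cc2)OC1=O
F3 | step 5 | (3R,4S,5S)-5-[4-(benzyloxy)phenyl]-3,4-dimethyldihydrofuran-2(3H)-one (3,4-cis) | C[C@@H]1[C@H](C)[C@@H](c2ccc(OCc3ccccc3)cc2)OC1=O
F4 | step 5 | (3R,4S,5S)-5-[4-(benzyloxy)phenyl]-3,4-dimethyloxolan-2-ol (anomeric mixture) | C[C@@H]1[C@H](C)[C@@H](c2ccc(OCc3ccccc3)cc2)OC1O
F5 | step 5 | 5-[4-(benzyloxy)phenyl]-3,4-dimethyl-2-(phenylsulfonyl)oxolane (anomeric mixture, ring configuration as in F4) | C[C@@H]1[C@H](C)[C@@H](c2ccc(OCc3ccccc3)cc2)OC1S(=O)(=O)c1ccccc1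
F6 | step 5 | tri-O-benzyl ether of 25 | C[C@@H]1[C@H](C)[C@@H](c2ccc(OCc3ccccc3)cc2)O[C@H]1c1ccc(OCc2ccccc2)c([C@H](C)Cc2ccc(OCc3ccccc3)cc2)c1
F7 | step 12 | 3-[4-(benzyloxy)phenyl]tetrahydro-1H,3H-thieno[3,4-c]furan-1-yl acetate (anomeric mixture, ring configuration as in 10) | C2[C@@H]1[C@H](CS2)[C@@H](c3ccc(OCc4ccccc4)cc3)OC1OC(C)=O
F8 | step 12 | (R)-1-(benzyloxy)-2-{1-[4-(benzyloxy)phenyl]propan-2-yl}benzene | C[C@H](Cc1ccc(OCc2ccccc2)cc1)c1ccccc1OCc1ccccc1
F9 | step 13 | tri-O-benzyl ether of 25 (same structure as F6) | C[C@@H]1[C@H](C)[C@@H](c2ccc(OCc3ccccc3)cc2)O[C@H]1c1ccc(OCc2ccccc2)c([C@H](C)Cc2ccc(OCc3ccccc3)cc2)c1
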